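## Retrosynthetic overview

1. The C3–Br bond is made last, by electrophilic bromination of 4,6-dibromoindole. The benzene ring and its two bromines are bought as 3,5-dibromoaniline, whose two ortho positions are equivalent, so the 4,6-pattern is fixed from the start.
2. Only the pyrrole ring is built. It closes at N1–C2 from an o-aminoaryl(methylsulfanyl)acetaldehyde acetal, and the 3-SMe group left by the coupling is shed in the same acid pot.
3. The key disconnection is C3–C3a. The aniline ortho carbon and the aldehyde α-carbon are both innate donors. The aniline is polarity-reversed by oxidation at N (N–Cl, then N–S+, an o-aminoaryl cation equivalent), and the bond forms by a [2,3]-shift of the S-ylide of MeSCH2CH(OMe)2.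
4. Order: C3–C3a bond, then pyrrole closure with desulfenylation, then C3 bromination.

Assumption: the target is planar and has no stereocentre, so "single enantiomer" needs no stereocontrol and the SMILES carry no stereodescriptors.

## Route

Step 1
Reactants: 1 3,5-dibromoaniline; 2 (methylsulfanyl)acetaldehyde dimethyl acetal
Product: 6 3,5-dibromo-2-[2,2-dimethoxy-1-(methylsulfanyl)ethyl]aniline (racemic), via N-chloro-3,5-dibromoaniline 3 (not isolated), via azasulfonium chloride 4 (not isolated), via sulfonium ylide 5 (not isolated)
Conditions: t-BuOCl (1.05 equiv), CH2Cl2, −78 °C, 30 min; 2 (1.3 equiv), −78 °C, 2 h; Et3N (2 equiv), −78 °C → 40 °C, 2 h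
Reagents that add atoms: tert-butyl hypochlorite, CC(C)(C)OCl (supplies the Cl of intermediates 3 and 4 only; all heavy atoms of 6 come from 1 and 2)
Why: Gassman ortho-alkylation, in which N-chlorination and S-attack turn the innately nucleophilic aniline into azasulfonium salt 4 (an o-aminoaryl cation equivalent), so that in ylide 5 the α-carbon of the masked aldehyde, itself an innate donor, bonds to the ortho carbon by a [2,3]-sigmatropic (Sommelet–Hauser-type) shift that breaks the weak N–S bond, needs no ring nucleophilicity and can only reach the two equivalent ortho sites; the new benzylic stereocentre forms racemic and is erased in step 2.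

Step 2
Reactants: 6 3,5-dibromo-2-[2,2-dimethoxy-1-(methylsulfanyl)ethyl]aniline
Product: 8 4,6-dibromo-1H-indole, via 4,6-dibromo-3-(methylsulfanyl)-1H-indole 7 (not isolated)
Conditions: thiosalicylic acid (2.5 equiv), TFA, 0 °C → 50 °C, 4 h; aq NaHCO3 wash
Reagents that add atoms: none
Why: Acid-mediated Gassman indole ring closure followed by protodesulfenylation, in which TFA ionises the acetal, the aniline N adds to the oxocarbenium ion and loss of two MeOH aromatises to 7, whose C3-protonated 3H-indolium form passes MeS+ to the thiol (sulfenyl transfer helped by relief of 3-SMe/4-Br peri strain), a non-reductive removal that leaves both C–Br bonds untouched and destroys the only stereocentre.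

Step 3
Reactants: 8 4,6-dibromo-1H-indole
Product: 9 3,4,6-tribromo-1H-indole
Conditions: NBS (1.0 equiv), DMF, 0 °C, dark, 30 min
Reagents that add atoms: N-bromosuccinimide, O=C1CCC(=O)N1Br
Why: Electrophilic aromatic substitution at the enamine-like C3, still by far the most nucleophilic position of the deactivated indole, with exactly one equivalent of NBS at low temperature so that the reaction stops before C2 is attacked; no stereocentre is involved.

## Compound list

1 | 3,5-dibromoaniline | Nc1cc(Br)cc(Br)c1 | starting material
2 | (methylsulfanyl)acetaldehyde dimethyl acetal (1,1-dimethoxy-2-(methylsulfanyl)ethane) | COC(CSC)OC | starting material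
3 | N-chloro-3,5-dibromoaniline | ClNc1cc(Br)cc(Br)c1 | intermediate
4 | (3,5-dibromoanilino)(2,2-dimethoxyethyl)(methyl)sulfonium chloride (racemic at S) | C[S+](CC(OC)OC)Nc1cc(Br)cc(Br)c1.[Cl-] | intermediate
5 | S-ylide of 4, carbanion on the carbon between S+ and the acetal carbon | C[S+]([CH-]C(OC)OC)Nc1cc(Br)cc(Br)c1 | intermediate
6 | 3,5-dibromo-2-[2,2-dimethoxy-1-(methylsulfanyl)ethyl]aniline (racemic) | COC(OC)C(SC)c1c(N)cc(Br)cc1Br | intermediate
7 | 4,6-dibromo-3-(methylsulfanyl)-1H-indole | CSc1c[nH]c2cc(Br)cc(Br)c12 | intermediate
8 | 4,6-dibromo-1H-indole | Brc1cc(Br)c2cc[nH]c2c1 | intermediate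
9 | 3,4,6-tribromo-1H-indole | Brc1cc(Br)c2c(Br)c[nH]c2c1 | target

## Step count and risks

Total step count: 3. Longest linear sequence: 3.

**Step 1 (highest risk).**
- Aniline 1 is strongly deactivated, so the N-deprotonated (sulfilimine) tautomer of 5 can become a resting state.
- The ylide has no carbonyl stabilisation, so deprotonation at S–CH3 can compete.
- The new bond has to form next to a bromine.

The fallback sets out from 1 and comes back at 8. It keeps the polarity-reversed aniline but uses a carbonyl-stabilised ylide at the ester oxidation level, and it removes sulfur before the indole exists.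
- Compound 3 is generated as before and trapped with ethyl (methylsulfanyl)acetate to give (3,5-dibromoanilino)(2-ethoxy-2-oxoethyl)(methyl)sulfonium chloride F1.
- Et3N triggers the [2,3]-shift to ethyl 2-(2-amino-4,6-dibromophenyl)-2-(methylsulfanyl)acetate F2.
- Dilute HCl lactamises this to 4,6-dibromo-3-(methylsulfanyl)indolin-2-one F3.
- Zinc dust in AcOH at rt cleaves the α-carbonyl C–S bond without touching the aryl bromides, giving 4,6-dibromoindolin-2-one F4.
- BH3·THF reduces and dehydrates the lactam to 8.

**Step 2.**
- The 2,3-unsubstituted indole 8 can oligomerise in TFA.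
- The deactivated 7 may protonate at C3 only reluctantly.
- The sulfenyl group can migrate from C3 to C2.

The fallback sets out from 6 and comes back at 8. It replaces acidolytic sulfenyl transfer with neutral reductive C–S hydrogenolysis.
- Compound 6 is closed with 2 M aq HCl/Et2O at rt only, and 7 is isolated.
- Compound 7 is then stirred briefly with acetone-deactivated W-2 Raney nickel in EtOH at 0 °C to rt. The reaction is monitored and stopped before hydrodebromination begins.
- This fallback makes no compound outside the list (F0).

**Step 3.**
- A second bromination at C2 can occur.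
- The 4-Br slows attack at C3 through peri hindrance.
- The N–H 3-bromoindole is sensitive to acid and light during isolation.

The fallback sets out from 8 and comes back at 9. It uses a bulky N-silyl group to shield C2 and stabilise the bromide.
- NaH/TBSCl in THF gives 4,6-dibromo-1-(tert-butyldimethylsilyl)indole F5.
- NBS in THF at −78 °C gives 3,4,6-tribromo-1-(tert-butyldimethylsilyl)indole F6, which can be purified on silica.
- TBAF in THF at 0 °C releases 9.

## Further compounds

F1 | step 1 | (3,5-dibromoanilino)(2-ethoxy-2-oxoethyl)(methyl)sulfonium chloride | CCOC(=O)C[S+](C)Nc1cc(Br)cc(Br)c1.[Cl-]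
F2 | step 1 | ethyl 2-(2-amino-4,6-dibromophenyl)-2-(methylsulfanyl)acetate (racemic) | CCOC(=O)C(SC)c1c(N)cc(Br)cc1Br
F3 | step 1 | 4,6-dibromo-3-(methylsulfanyl)indolin-2-one (racemic) | CSC1C(=O)Nc2cc(Br)cc(Br)c12
F4 | step 1 | 4,6-dibromoindolin-2-one | O=C1Cc2c(Br)cc(Br)cc2N1
F0 | step 2 | none | none
F5 | step 3 | 4,6-dibromo-1-(tert-butyldimethylsilyl)indole | CC(C)(C)[Si](C)(C)n1ccc2c(Br)cc(Br)cc12
F6 | step 3 | 3,4,6-tribromo-1-(tert-butyldimethylsilyl)indole | CC(C)(C)[Si](C)(C)n1cc(Br)c2c(Br)cc(Br)cc12
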